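**Retrosynthetic overview**
1. Target 5 ⇐ bis(acetonide) 4 by ketal hydrolysis; this last event opens the two temporary dioxole rings.
2. 4 ⇐ bis(acetonide) 2 by the key disconnection: the two aryl C–OMe bonds, made by a one-flask C–H borylation / copper methoxylation ortho to the dioxole oxygen.
3. 2 ⇐ meso-NDGA 1 (commercial bulk antioxidant, sold as the meso form) plus 2,2-dimethoxypropane; 1 brings the whole C18 skeleton and both stereocentres.
4. Ring order: no carbocycle is built; the two 1,3-dioxole rings are closed first (step 1) and opened last (step 3).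

Assumption: the SMILES encodes the (2R,3S) meso diastereomer, which is achiral, so "single enantiomer" is read as "this single stereoisomer"; the meso relationship is bought with 1 and is never touched.

**Step 1**
Reactants: 1 meso-nordihydroguaiaretic acid, 4,4'-[(2R,3S)-2,3-dimethylbutane-1,4-diyl]dibenzene-1,2-diol
Product: 2 5,5'-[(2R,3S)-2,3-dimethylbutane-1,4-diyl]bis(2,2-dimethyl-1,3-benzodioxole)
Conditions: Me2C(OMe)2 (6 equiv), TsOH·H2O (5 mol%), PhMe, reflux, distillate through 4 Å MS, Ar
Reagents that add atoms: 2,2-dimethoxypropane, COC(C)(C)OC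
Why: Acid-catalysed transketalisation (acetonide formation) closes a five-membered ketal on each catechol while methanol is trapped on the sieves, and the two methyl-bearing stereocentres, present as the meso pair in 1, are not involved.

**Step 2**
Reactants: 2 5,5'-[(2R,3S)-2,3-dimethylbutane-1,4-diyl]bis(2,2-dimethyl-1,3-benzodioxole)
Product: 4 6,6'-[(2R,3S)-2,3-dimethylbutane-1,4-diyl]bis(4-methoxy-2,2-dimethyl-1,3-benzodioxole), via bis(pinacolboronate) 3 (not isolated)
Conditions: [Ir(OMe)(cod)]2 (2.5 mol%), dtbpy (5 mol%), B2pin2 (2.4 equiv), THF, 80 °C; concentrate in vacuo; then Cu(OAc)2 (30 mol% per boron), DMAP (1 equiv per boron), 4 Å MS, MeOH–CH2Cl2 (1:1), O2 (1 atm), 40 °C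
Reagents that add atoms: methanol, CO; bis(pinacolato)diboron, CC1(C)OB(OC1(C)C)B1OC(C)(C)C(C)(C)O1 (its boron stays only in intermediate 3)
Why: Proposed new method: a one-flask double formal C–H methoxylation, not yet shown on a 2,2-dimethylbenzodioxole or on both rings of a lignan, in which the trivalent iridium tris(boryl) complex (dtbpy)Ir(Bpin)3 cleaves on each ring only the C–H ortho to the tied-back dioxole oxygen and meta to the side chain (most acidic and unhindered, whereas the other two ring C–H bonds sit next to the benzylic CH2), and the crude aryl–Bpin then transmetalates to a divalent copper methoxide, is oxidised to a trivalent aryl copper methoxide and reductively eliminates the aryl C–OMe bond while O2 turns the copper over; the closest known reaction types are the iridium-catalysed ortho C–H borylation of 1,3-benzodioxoles and the Chan–Lam etherification of arylboron reagents with alcohols, and no stereocentre is formed or touched.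

**Step 3**
Reactants: 4 6,6'-[(2R,3S)-2,3-dimethylbutane-1,4-diyl]bis(4-methoxy-2,2-dimethyl-1,3-benzodioxole)
Product: 5 5,5'-[(2R,3S)-2,3-dimethylbutane-1,4-diyl]bis(3-methoxybenzene-1,2-diol)
Conditions: TFA–H2O (9:1), Ar, rt
Reagents that add atoms: none
Why: Acid-catalysed ketal hydrolysis, the standard unmasking of catechol acetonides, releases acetone from each dioxole while the aryl methyl ethers and the unactivated C–H stereocentres are inert, so the meso configuration reaches 5 unchanged.

**Compound list**
1 | meso-nordihydroguaiaretic acid, 4,4'-[(2R,3S)-2,3-dimethylbutane-1,4-diyl]dibenzene-1,2-diol | Oc1ccc(C[C@@H](C)[C@@H](C)Cc2ccc(O)c(O)c2)cc1O | starting material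
2 | 5,5'-[(2R,3S)-2,3-dimethylbutane-1,4-diyl]bis(2,2-dimethyl-1,3-benzodioxole) | CC1(C)Oc2ccc(C[C@@H](C)[C@@H](C)Cc3ccc4OC(C)(C)Oc4c3)cc2O1 | intermediate
3 | 6,6'-[(2R,3S)-2,3-dimethylbutane-1,4-diyl]bis[2,2-dimethyl-4-(4,4,5,5-tetramethyl-1,3,2-dioxaborolan-2-yl)-1,3-benzodioxole] | CC1(C)Oc2c(B3OC(C)(C)C(C)(C)O3)cc(C[C@@H](C)[C@@H](C)Cc3cc(B4OC(C)(C)C(C)(C)O4)c4OC(C)(C)Oc4c3)cc2O1 | intermediate
4 | 6,6'-[(2R,3S)-2,3-dimethylbutane-1,4-diyl]bis(4-methoxy-2,2-dimethyl-1,3-benzodioxole) | CC1(C)Oc2c(OC)cc(C[C@@H](C)[C@@H](C)Cc3cc(OC)c4OC(C)(C)Oc4c3)cc2O1 | intermediate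
5 | 5,5'-[(2R,3S)-2,3-dimethylbutane-1,4-diyl]bis(3-methoxybenzene-1,2-diol), meso | COc1cc(C[C@@H](C)[C@@H](C)Cc2cc(O)c(O)c(OC)c2)cc(O)c1O | target

**Total step count:** 3. **Longest linear sequence:** 3.

**Steps most likely to fail**

Step 2 (the proposed new step). The weak half is the copper stage. An aryl–Bpin flanked by an oxygen transmetalates slowly, so protodeboronation back to 2 or hydroxylation can outrun methoxylation, and both rings must react. The fallback uses known chemistry only. It sets out from 3, this time isolated by filtration through silica after the borylation, and comes back to the route at 4. Compound 3 is oxidised with NaBO3·4H2O in THF–H2O at rt (boron-to-oxygen 1,2-shift) to the bis-phenol 6,6'-[(2R,3S)-2,3-dimethylbutane-1,4-diyl]bis(2,2-dimethyl-1,3-benzodioxol-4-ol) F1. F1 is then methylated with MeI and K2CO3 in acetone at 50 °C (Williamson ether synthesis) to give 4. The C–O bond is thus made by oxidation and alkylation instead of copper coupling, at the cost of one step.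

Step 1. Catechol acetonides form reluctantly, so the mono-ketal may persist, and hot acid with an acetone equivalent can C-alkylate the electron-rich rings. The fallback changes the protecting group and the way it is put on. It sets out from 1 and comes back to the route at 5. Dehydrative ketalisation with cyclohexanone (TsOH·H2O, PhMe, Dean–Stark), which is thermodynamically easier for catechols, gives the bis(cyclohexylidene ketal) 5,5'-[(2R,3S)-2,3-dimethylbutane-1,4-diyl]bis(spiro[1,3-benzodioxole-2,1'-cyclohexane]) F2. The step 2 sequence then passes through the bis-boronate 6,6'-[(2R,3S)-2,3-dimethylbutane-1,4-diyl]bis[4-(4,4,5,5-tetramethyl-1,3,2-dioxaborolan-2-yl)spiro[1,3-benzodioxole-2,1'-cyclohexane]] F3, formed in the flask. It delivers the bis(methoxy) ketal 6,6'-[(2R,3S)-2,3-dimethylbutane-1,4-diyl]bis(4-methoxyspiro[1,3-benzodioxole-2,1'-cyclohexane]) F4. TFA–H2O (9:1) at rt then gives 5.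

Step 3. The freed 3-methoxycatechol rings are easily air-oxidised to o-quinones, and the liberated acetone can re-alkylate them in strong protic acid. The fallback replaces hydrolysis by a non-aqueous Lewis-acid ketal exchange. It sets out from 4 and comes back to the route at 5. Treatment with 1,3-propanedithiol (2.5 equiv) and BF3·OEt2 in CH2Cl2 at 0 °C traps the isopropylidene unit irreversibly as its dithiane in a reducing medium. This fallback makes no new compound (F0).

**Further compounds**
F1 | step 2 | 6,6'-[(2R,3S)-2,3-dimethylbutane-1,4-diyl]bis(2,2-dimethyl-1,3-benzodioxol-4-ol) | CC1(C)Oc2c(O)cc(C[C@@H](C)[C@@H](C)Cc3cc(O)c4OC(C)(C)Oc4c3)cc2O1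
F2 | step 1 | 5,5'-[(2R,3S)-2,3-dimethylbutane-1,4-diyl]bis(spiro[1,3-benzodioxole-2,1'-cyclohexane]) | C1CCC2(CC1)Oc1ccc(C[C@@H](C)[C@@H](C)Cc3ccc4OC5(CCCCC5)Oc4c3)cc1O2
F3 | step 1 | 6,6'-[(2R,3S)-2,3-dimethylbutane-1,4-diyl]bis[4-(4,4,5,5-tetramethyl-1,3,2-dioxaborolan-2-yl)spiro[1,3-benzodioxole-2,1'-cyclohexane]] | C1CCC2(CC1)Oc1c(B3OC(C)(C)C(C)(C)O3)cc(C[C@@H](C)[C@@H](C)Cc3cc(B4OC(C)(C)C(C)(C)O4)c4OC5(CCCCC5)Oc4c3)cc1O2
F4 | step 1 | 6,6'-[(2R,3S)-2,3-dimethylbutane-1,4-diyl]bis(4-methoxyspiro[1,3-benzodioxole-2,1'-cyclohexane]) | C1CCC2(CC1)Oc1c(OC)cc(C[C@@H](C)[C@@H](C)Cc3cc(OC)c4OC5(CCCCC5)Oc4c3)cc1O2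
F0 | step 3 | none | none
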